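Leftovers first: each substrate takes one partner or one rival reagent, so at least 1.00 of partner and 2.00 of rival reagent, solid and dissolved counted together, stay over.

    substrate + partner → target (k1 = 0.23 M⁻¹ s⁻¹)
    substrate + rival reagent → side product (k2 = 1.4 M⁻¹ s⁻¹)
    solid rival reagent ⇌ rival reagent, rate k3*(cs3 - [rival reagent]) while solid is left; crystals form when [rival reagent] > cs3 (cs3 = 14 mM, k3 = 0.17 s⁻¹)

substrate 18 mM; partner 2.00 equiv; solid rival reagent 3.00 equiv; time 15 min

- ash: doubling the amount of partner, all else as stated
- maple: doubling the solubility in step 3, all else as stated
- oak: doubling the dissolution coefficient of step 3, all else as stated

- as a solid, counted per litre of solution: solid rival reagent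
- at the start none of the solid rival reagent is in solution
- run time (flask): 15 min

- the target standing at 15 min, as a percentage of the substrate charged
- the change that raises the amount of target at 15 min, in percent of the substrate charged most ("none" if none brings more than 2 percentage points) (ash / maple / oak / none)
- amount of target at 15 min, in percent of the substrate charged, after maple

- Freeze the two competitors, and count everything as a fraction of the substrate charge.
- Dissolved rival reagent rises no higher than saturation, 0.778 of the charge. The selectivity factor, second step over first, is 6.09.
- The partner share is 29.7%: the first step's rate over both steps' rates, with partner frozen at its charge and rival reagent at saturation.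
- With those levels, substrate lives 0.598 min, against a run of 15 min. So you ask how the charge divides, not how far it gets.
- Now the bound from below. You keep rival reagent at saturation and let partner sag. Partner at its floor gives 17.4%. Partner at its likely mean, lowered by half the share, gives about 28.1%.
- Now the bound from above. Full substrate holds rival reagent down to 0.677 of the charge, which gives a share of 32.7%.
- Rival reagent also starts from nothing. That lag of 5.12 s hands the first step 4.24% of the charge, which lifts the top to 35.5%.
- I commit to the middle, 31.8%. Doubling the solubility gives a share of 17.4%. Recomputing the share for each change, the winner is ash.
- The forecast says 32%, inside the bracket, with ash best and 21% after maple, reasoning that “the yield is set purely by selectivity”.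
- The simulation gives 32.0%, with ash best at 18 percentage points and 20.8% after maple. That is 2.3 points above the partner share and inside the bracket. In the flask, rival reagent stands at 98.2% of saturation at 1.50 min. Now put the neighbour with 7.2 mM of substrate into the partner share. Saturation there counts 1.94 of its charge, the share is 14.5%, and that neighbour holds 15.8% target.

The rate constants were drawn at random within sensible limits; the flask was simulated.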